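Ring A is disconnected at C4'–C5', C6'–C1' and C3'–C4' into a four-carbon vinylketene and a two-carbon ynol ether. Heating a 3-silyloxy-4-prenylcyclobutenone (made from prenylketene and a silyl ynol ether by [2+2] cycloaddition) with methoxyethyne should build, in one pericyclic cascade (Danheiser benzannulation), the whole 2',4',6'-trioxygenated ring A, its C3' prenyl group held between the C2' and C4' oxygens and its methoxy group at C6'; the pattern follows directly from the way the two fragments join. Desilylation then gives a symmetric resorcinol, whose bis-MOM ether is lithiated at either equivalent ring C–H, acylated with a p-coumaric Weinreb amide and deprotected to xanthohumol.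

Key step: step 5

Remark: ring A is numbered C1'–C6' as in the chalcone; because diol 16 is symmetric, the new hydroxyl carbon of 15 is taken as C4'. Methoxyethyne is not a shelf reagent and is therefore made in step 4 and used as a cold toluene solution.

Step 1
Reactants: 1 ethyl dibromoacetate
Product: 3 (triisopropylsilyloxy)ethyne, via lithium ethynolate 2 (not isolated)
Conditions: t-BuLi (4 equiv), THF, −78 → 0 °C; TIPSCl, −78 °C → rt; aq. NaHCO3
Reagents that add atoms: triisopropylsilyl chloride, CC(C)[Si](Cl)(C(C)C)C(C)C
Why: Two consecutive bromine–lithium exchanges should turn the dibromoester into an ester dianion that expels LiOEt to leave ynolate 2 (ynolate synthesis by cleavage of ester dianions), and the bulky silyl chloride reacts at oxygen, not carbon (O-silylation of an ynolate), any lithium left on the alkyne terminus being protonated on work-up.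

Step 2
Reactants: 4 5-methylhex-4-enoic acid
Product: 5 5-methylhex-4-enoyl chloride
Conditions: (COCl)2, cat. DMF, CH2Cl2, 0 °C → rt
Reagents that add atoms: oxalyl chloride, O=C(Cl)C(Cl)=O
Why: Chloroiminium (Vilsmeier-type) activation converts the acid into its chloride under cold, anhydrous conditions (acid chloride formation) that should not touch the trisubstituted alkene.

Step 3
Reactants: 5 5-methylhex-4-enoyl chloride; 3 (triisopropylsilyloxy)ethyne
Product: 7 4-(3-methylbut-2-enyl)-3-(triisopropylsilyloxy)cyclobut-2-en-1-one (racemic), via prenylketene 6 (not isolated)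
Conditions: Et3N, Et2O, rt, slow addition of 5
Reagents that add atoms: none
Why: Dehydrochlorination gives aldoketene 6, which is trapped as it forms by the electron-rich ynol ether in a ketene–alkyne [2+2] cycloaddition whose polarity (alkyne CH terminus to the ketene carbonyl carbon) places silyloxy at C3 and prenyl at C4; the C4 stereocentre forms racemic and is erased in step 5.

Step 4
Reactants: 8 chloroacetaldehyde dimethyl acetal
Product: 10 methoxyethyne, via sodium methoxyacetylide 9 (not isolated)
Conditions: NaNH2 (3 equiv), liq. NH3, −33 °C; sat. aq. NaCl, −70 °C; distilled into cold toluene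
Reagents that add atoms: none
Why: NaNH2 removes methanol and then HCl from the chloroacetal (double β-elimination, the standard alkoxyacetylene synthesis) and holds the product as its acetylide until a cold aqueous quench releases the volatile ynol ether.

Step 5
Reactants: 7 4-(3-methylbut-2-enyl)-3-(triisopropylsilyloxy)cyclobut-2-en-1-one; 10 methoxyethyne
Product: 15 5-methoxy-2-(3-methylbut-2-enyl)-3-(triisopropylsilyloxy)phenol, via siloxy vinylketene 11 (not isolated), via 4-vinylcyclobutenone 12 (not isolated), via dienylketene 13 (not isolated), via cyclohexadienone 14 (not isolated)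
Conditions: 10 (3 equiv), toluene, sealed tube, 80 → 110 °C
Reagents that add atoms: none
Why: Thermal conrotatory 4π opening of 7, the C4 prenyl group turning outward, gives vinylketene 11, which adds 10 in a regioselective [2+2] cycloaddition to give 12; the strained ring of 12 opens in turn to dienylketene 13, whose 6π ring closure gives dienone 14, and enolisation delivers phenol 15. The closest known reaction type is the Danheiser benzannulation of cyclobutenones with alkoxy- and silyloxyacetylenes. Ring A is closed by the thermally allowed disrotatory 6π electrocyclisation of 13 (bond C3'–C4'), after the cycloaddition has made C4'–C5' and C6'–C1'. No stereocentre survives, because the centres of 7, 12 and 14 are lost on aromatisation. The one selectivity needed is the orientation of the [2+2]: the methoxy group polarises the alkyne so that its CH terminus bonds to the ketene carbonyl carbon, so methoxy ends up 1,3 to the new hydroxyl and the prenyl-bearing carbon lies between the two oxygenated carbons derived from 7. Methoxyethyne has no β-hydrogen for retro-ene loss of ketene, and no acid, base or metal is present that could attack the prenyl double bond.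

Step 6
Reactants: 15 5-methoxy-2-(3-methylbut-2-enyl)-3-(triisopropylsilyloxy)phenol
Product: 16 5-methoxy-2-(3-methylbut-2-enyl)benzene-1,3-diol
Conditions: TBAF, AcOH, THF, 0 °C → rt
Reagents that add atoms: none
Why: Fluoride cleaves the aryl Si–O bond (fluoride-mediated desilylation) while acetic acid keeps the electron-rich product protonated, and the resulting diol is symmetric so that its two ring C–H positions become equivalent.

Step 7
Reactants: 16 5-methoxy-2-(3-methylbut-2-enyl)benzene-1,3-diol
Product: 17 5-methoxy-1,3-bis(methoxymethoxy)-2-(3-methylbut-2-enyl)benzene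
Conditions: MOMCl, iPr2NEt, CH2Cl2, 0 °C → rt
Reagents that add atoms: chloromethyl methyl ether, COCCl
Why: Both phenols are alkylated at oxygen by the α-chloro ether under amine base (Williamson-type acetal formation), which masks the acidic protons and installs the directing groups for step 10.

Step 8
Reactants: 18 (E)-4-hydroxycinnamic acid
Product: 19 (E)-3-(4-hydroxyphenyl)-N-methoxy-N-methylprop-2-enamide
Conditions: MeNHOMe·HCl, EDC·HCl, HOBt, iPr2NEt, DMF, 0 °C → rt
Reagents that add atoms: N,O-dimethylhydroxylamine hydrochloride, CNOC.Cl
Why: Carbodiimide/HOBt activation couples the acid with the hydroxylamine (amide coupling) faster than the free phenol is acylated, and the E alkene of 18 is carried through unchanged.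

Step 9
Reactants: 19 (E)-3-(4-hydroxyphenyl)-N-methoxy-N-methylprop-2-enamide
Product: 20 (E)-N-methoxy-3-[4-(methoxymethoxy)phenyl]-N-methylprop-2-enamide
Conditions: MOMCl, iPr2NEt, CH2Cl2, 0 °C → rt
Reagents that add atoms: chloromethyl methyl ether, COCCl
Why: O-alkylation of the phenol (Williamson-type) removes the only acidic proton before the organolithium step and gives a protecting group of the same kind as those on ring A.

Step 10
Reactants: 17 5-methoxy-1,3-bis(methoxymethoxy)-2-(3-methylbut-2-enyl)benzene; 20 (E)-N-methoxy-3-[4-(methoxymethoxy)phenyl]-N-methylprop-2-enamide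
Product: 23 (E)-1-[6-methoxy-2,4-bis(methoxymethoxy)-3-(3-methylbut-2-enyl)phenyl]-3-[4-(methoxymethoxy)phenyl]prop-2-en-1-one, via aryllithium 21 (not isolated), via lithium hemiaminal adduct 22 (not isolated)
Conditions: n-BuLi, TMEDA, THF, 0 °C; 20, −78 → 0 °C; aq. NH4Cl
Reagents that add atoms: none
Why: n-BuLi/TMEDA should deprotonate one of the two equivalent ring C–H positions, each flanked by OMOM and OMe (directed ortho metalation), and aryllithium 21 adds to the amide carbonyl to give chelate 22, which releases the ketone only on work-up so that no second addition occurs (Weinreb ketone synthesis); the E alkene comes from 20.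

Step 11
Reactants: 23 (E)-1-[6-methoxy-2,4-bis(methoxymethoxy)-3-(3-methylbut-2-enyl)phenyl]-3-[4-(methoxymethoxy)phenyl]prop-2-en-1-one
Product: 24 xanthohumol [(E)-1-[2,4-dihydroxy-6-methoxy-3-(3-methylbut-2-enyl)phenyl]-3-(4-hydroxyphenyl)prop-2-en-1-one]
Conditions: aq. HCl (3 M), MeOH, rt
Reagents that add atoms: none
Why: Acid-catalysed acetal exchange with methanol removes all three MOM groups (MOM ether cleavage), the carbonyl-flanked 2'-OMOM first, and dilute acid at room temperature should leave the prenyl alkene and the open-chain E chalcone intact.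

Compound list
1 | ethyl dibromoacetate | CCOC(=O)C(Br)Br | starting material
2 | lithium ethynolate | [Li+].[O-]C#C | intermediate
3 | (triisopropylsilyloxy)ethyne | C#CO[Si](C(C)C)(C(C)C)C(C)C | intermediate
4 | 5-methylhex-4-enoic acid | CC(C)=CCCC(O)=O | starting material
5 | 5-methylhex-4-enoyl chloride | CC(C)=CCCC(Cl)=O | intermediate
6 | prenylketene (5-methylhexa-1,4-dien-1-one) | CC(C)=CCC=C=O | intermediate
7 | 4-(3-methylbut-2-enyl)-3-(triisopropylsilyloxy)cyclobut-2-en-1-one (racemic) | O=C1C=C(O[Si](C(C)C)(C(C)C)C(C)C)C1CC=C(C)C | intermediate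
8 | chloroacetaldehyde dimethyl acetal | COC(CCl)OC | starting material
9 | sodium methoxyacetylide | [Na+].[C-]#COC | intermediate
10 | methoxyethyne | COC#C | intermediate
11 | (3Z)-7-methyl-3-(triisopropylsilyloxy)octa-1,3,6-trien-1-one | O=C=C/C(O[Si](C(C)C)(C(C)C)C(C)C)=C/CC=C(C)C | intermediate
12 | 3-methoxy-4-[(1Z)-5-methyl-1-(triisopropylsilyloxy)hexa-1,4-dien-1-yl]cyclobut-2-en-1-one (racemic) | O=C1C=C(OC)C1/C(O[Si](C(C)C)(C(C)C)C(C)C)=C/CC=C(C)C | intermediate
13 | (3E,5Z)-3-methoxy-9-methyl-5-(triisopropylsilyloxy)deca-1,3,5,8-tetraen-1-one | O=C=C/C(OC)=C\C(O[Si](C(C)C)(C(C)C)C(C)C)=C\CC=C(C)C | intermediate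
14 | 3-methoxy-6-(3-methylbut-2-enyl)-5-(triisopropylsilyloxy)cyclohexa-2,4-dien-1-one (racemic) | O=C1C=C(OC)C=C(O[Si](C(C)C)(C(C)C)C(C)C)C1CC=C(C)C | intermediate
15 | 5-methoxy-2-(3-methylbut-2-enyl)-3-(triisopropylsilyloxy)phenol | COc1cc(O)c(CC=C(C)C)c(O[Si](C(C)C)(C(C)C)C(C)C)c1 | intermediate
16 | 5-methoxy-2-(3-methylbut-2-enyl)benzene-1,3-diol | COc1cc(O)c(CC=C(C)C)c(O)c1 | intermediate
17 | 5-methoxy-1,3-bis(methoxymethoxy)-2-(3-methylbut-2-enyl)benzene | COCOc1cc(OC)cc(OCOC)c1CC=C(C)C | intermediate
18 | (E)-4-hydroxycinnamic acid | OC(=O)/C=C/c1ccc(O)cc1 | starting material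
19 | (E)-3-(4-hydroxyphenyl)-N-methoxy-N-methylprop-2-enamide | CON(C)C(=O)/C=C/c1ccc(O)cc1 | intermediate
20 | (E)-N-methoxy-3-[4-(methoxymethoxy)phenyl]-N-methylprop-2-enamide | CON(C)C(=O)/C=C/c1ccc(OCOC)cc1 | intermediate
21 | [6-methoxy-2,4-bis(methoxymethoxy)-3-(3-methylbut-2-enyl)phenyl]lithium | [Li]c1c(OC)cc(OCOC)c(CC=C(C)C)c1OCOC | intermediate
22 | lithium (E)-1-[6-methoxy-2,4-bis(methoxymethoxy)-3-(3-methylbut-2-enyl)phenyl]-1-[methoxy(methyl)amino]-3-[4-(methoxymethoxy)phenyl]prop-2-en-1-olate (racemic) | [Li+].[O-]C(/C=C/c1ccc(OCOC)cc1)(N(C)OC)c1c(OC)cc(OCOC)c(CC=C(C)C)c1OCOC | intermediate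
23 | (E)-1-[6-methoxy-2,4-bis(methoxymethoxy)-3-(3-methylbut-2-enyl)phenyl]-3-[4-(methoxymethoxy)phenyl]prop-2-en-1-one | COCOc1cc(OC)c(C(=O)/C=C/c2ccc(OCOC)cc2)c(OCOC)c1CC=C(C)C | intermediate
24 | xanthohumol, (E)-1-[2,4-dihydroxy-6-methoxy-3-(3-methylbut-2-enyl)phenyl]-3-(4-hydroxyphenyl)prop-2-en-1-one | COc1cc(O)c(CC=C(C)C)c(O)c1C(=O)/C=C/c1ccc(O)cc1 | target

Total step count: 11. Longest linear sequence: 7 steps (steps 1, 3, 5, 6, 7, 10, 11; the branch through step 2 is equally long).

Steps most likely to fail

Step 5. The donor-stabilised cyclobutenone may ring-open too slowly, so that the volatile alkyne escapes or the vinylketene is lost to self-condensation before it is trapped. The fallback takes ring A from the aromatic pool and introduces the prenyl group by directed metalation. No numbered compound made before the key step is of use once the benzannulation is given up, so this fallback sets out from purchased 5-methoxyresorcinol (COc1cc(O)cc(O)c1) instead of from 7 and 10. MOMCl and iPr2NEt give 1-methoxy-3,5-bis(methoxymethoxy)benzene F1. n-BuLi in THF at 0 °C should lithiate the carbon between the two OMOM groups to give [4-methoxy-2,6-bis(methoxymethoxy)phenyl]lithium F2. Prenyl bromide with catalytic CuI then gives 17, where the fallback comes back to the route.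

Step 10. Deprotonation may take place at the benzylic–allylic CH2 of the prenyl group (lateral metalation) instead of on the ring, or the hindered aryllithium may add sluggishly. The fallback generates the same aryllithium by halogen–metal exchange and sets out from 17. NBS in MeCN at −30 °C should brominate one of the two equivalent, highly activated ring positions in preference to the prenyl alkene, giving 2-bromo-1-methoxy-3,5-bis(methoxymethoxy)-4-(3-methylbut-2-enyl)benzene F3. Bromine–lithium exchange with t-BuLi (2 equiv) in THF at −78 °C, far faster than any deprotonation, gives aryllithium 21, where the fallback comes back to the route and continues with 20 to 23.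

Step 1. The parent ynolate may be metalated further or silylated at carbon, and the small ynol ether may be lost on isolation. The fallback reaches 7 without any silyl ynol ether and sets out from acid chloride 5. Et3N in the presence of purchased ethoxyethyne (CCOC#C) gives, via ketene 6, 3-ethoxy-4-(3-methylbut-2-enyl)cyclobut-2-en-1-one F4 (racemic). Brief treatment with dilute aq. HCl in THF hydrolyses the vinylogous ester to 3-hydroxy-4-(3-methylbut-2-enyl)cyclobut-2-en-1-one F5 (racemic). TIPSCl and Et3N silylate its delocalised anion on oxygen; either oxygen leads to the same constitution because C4 is bonded to both oxygenated ring carbons. The product is 7, where the fallback comes back to the route.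

Further compounds
F1 | step 5 | 1-methoxy-3,5-bis(methoxymethoxy)benzene | COCOc1cc(OC)cc(OCOC)c1
F2 | step 5 | [4-methoxy-2,6-bis(methoxymethoxy)phenyl]lithium | [Li]c1c(OCOC)cc(OC)cc1OCOC
F3 | step 10 | 2-bromo-1-methoxy-3,5-bis(methoxymethoxy)-4-(3-methylbut-2-enyl)benzene | COCOc1cc(OC)c(Br)c(OCOC)c1CC=C(C)C
F4 | step 1 | 3-ethoxy-4-(3-methylbut-2-enyl)cyclobut-2-en-1-one (racemic) | CCOC1=CC(=O)C1CC=C(C)C
F5 | step 1 | 3-hydroxy-4-(3-methylbut-2-enyl)cyclobut-2-en-1-one (racemic) | OC1=CC(=O)C1CC=C(C)C
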